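## Retrosynthetic overview

1. Both flavan-3-ol halves, with rings A, B and C and all four stereocentres (2R,3S in each half), come intact from (+)-catechin 1. The only skeletal bond to make is the biaryl bond C6' (ring B, upper unit)–C6 (ring A, lower unit).
2. That bond is cut the way the plant oxidase is presumed to make it: the ring-B o-quinone of one unit (electrophile at C6') plus the phloroglucinol-type ring A of a second, unprotected unit (nucleophile).
3. Ring A of catechin reacts mainly at C8, so C8 is first blocked with bromine through transient silyl ethers 2 and 3 to give 8-bromocatechin 4. Compound 4 then plays both roles: its quinone 5 is attacked by a second molecule of 4 at C6, the only free ring-A carbon, giving dibromo dimer 6.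
4. Target 7 follows from 6 by hydrogenolysis of the two C–Br bonds.
5. Order of ring formation: no ring is built. The two chroman systems and the two catechol rings are carried through unchanged, and the halves are joined in the second of three steps.

Assumption: the target is read as a B-type dehydrodicatechin, both units (2R,3S), with no defined configuration about the biaryl axis; flavan numbering is used, primed atoms are ring B, and the "upper" unit is the one joined through ring B.

## Route

Step 1
Reactants: 1 (+)-catechin
Product: 4 8-bromo-(+)-catechin [(2R,3S)-8-bromo-2-(3,4-dihydroxyphenyl)chromane-3,5,7-triol], via penta-O-trimethylsilyl-(+)-catechin 2 (not isolated), via 8-bromo-penta-O-trimethylsilyl-(+)-catechin 3 (not isolated)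
Conditions: HMDS (4 equiv), TMSCl (5 mol %), MeCN, 60 °C, 2 h; evaporate; NBS (1.0 equiv), CH2Cl2, −78 → −20 °C, dark; then MeOH, HCl (cat.), 0 °C → rt
Reagents that add atoms: N-bromosuccinimide, O=C1CCC(=O)N1Br
Why: Persilylation turns ring A into a 5,7-bis(silyloxy) ether in which C6 is shielded between two OSiMe3 groups, so electrophilic aromatic bromination with NBS should go to C8 by analogy with tetra-O-benzyl- and tetra-O-methylcatechin, and mild acidic methanolysis then removes all five silyl groups without touching C–Br or the C2/C3 stereocentres (no stereocentre is formed).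

Step 2
Reactants: 4 8-bromo-(+)-catechin (two molecules: one is oxidised in the flask, the other adds as the nucleophile)
Product: 6 (2R,3S)-8-bromo-2-{2-[(2R,3S)-8-bromo-2-(3,4-dihydroxyphenyl)-3,5,7-trihydroxychroman-6-yl]-4,5-dihydroxyphenyl}chromane-3,5,7-triol, via ring-B o-quinone of 8-bromocatechin 5 (not isolated)
Conditions: NaIO4 (0.4 equiv, added over 30 min), 0.1 M NaH2PO4/H3PO4 buffer (pH 3.0)–MeCN 3:1, 0 °C → rt, 1 h, argon; preparative RP-18 HPLC, unreacted 4 recovered
Reagents that add atoms: none
Why: This is a biomimetic oxidative phenol coupling of the B-type dehydrodicatechin kind, in which NaIO4 oxidises the ring-B catechol of part of 4 to o-quinone 5, ring A of unoxidised 4 adds through C6 (the only ring-A carbon left free by the C8 bromine) to C6' of 5 in an acid-promoted Michael (1,4) addition, and enolisation restores the catechol; no stereocentre is formed or touched.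

Step 3
Reactants: 6 8,8''-dibromo derivative of the target
Product: 7 target
Conditions: H2 (1 atm), Pd(OH)2/C (10 mol % Pd), NaOAc (2.5 equiv), MeOH, rt, 2 h; filter under argon; RP-18
Reagents that add atoms: none
Why: Heterogeneous catalytic hydrogenolysis (hydrodehalogenation) of the two electron-rich aryl C–Br bonds, with NaOAc taking up the HBr, is the standard way to remove a C8 bromine blocking group from flavan-3-ols and leaves the benzylic C2–O bonds and all four stereocentres untouched at one atmosphere and room temperature.

## Compound list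

1 | (+)-catechin, (2R,3S)-2-(3,4-dihydroxyphenyl)chromane-3,5,7-triol | Oc1cc(O)c2c(c1)O[C@H](c1ccc(O)c(O)c1)[C@@H](O)C2 | starting material
2 | 3,5,7,3',4'-penta-O-trimethylsilyl-(+)-catechin (2R,3S) | C[Si](C)(C)Oc1cc(O[Si](C)(C)C)c2c(c1)O[C@H](c1ccc(O[Si](C)(C)C)c(O[Si](C)(C)C)c1)[C@@H](O[Si](C)(C)C)C2 | intermediate
3 | 8-bromo-3,5,7,3',4'-penta-O-trimethylsilyl-(+)-catechin (2R,3S) | C[Si](C)(C)Oc1cc(O[Si](C)(C)C)c2c(c1Br)O[C@H](c1ccc(O[Si](C)(C)C)c(O[Si](C)(C)C)c1)[C@@H](O[Si](C)(C)C)C2 | intermediate
4 | 8-bromo-(+)-catechin, (2R,3S)-8-bromo-2-(3,4-dihydroxyphenyl)chromane-3,5,7-triol | Oc1cc(O)c2c(c1Br)O[C@H](c1ccc(O)c(O)c1)[C@@H](O)C2 | intermediate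
5 | ring-B o-quinone of 8-bromo-(+)-catechin, 4-[(2R,3S)-8-bromo-3,5,7-trihydroxychroman-2-yl]cyclohexa-3,5-diene-1,2-dione | Oc1cc(O)c2c(c1Br)O[C@H](C1=CC(=O)C(=O)C=C1)[C@@H](O)C2 | intermediate
6 | 8,8''-dibromo derivative of the target, both units (2R,3S), Br on C8 of each ring A, biaryl bond from C6' of the upper ring B to C6 of the lower ring A | Oc1cc(O)c2c(c1Br)O[C@H](c1cc(O)c(O)cc1-c1c(O)c(Br)c3c(c1O)C[C@H](O)[C@@H](c1ccc(O)c(O)c1)O3)[C@@H](O)C2 | intermediate
7 | (2R,3S)-2-{2-[(2R,3S)-2-(3,4-dihydroxyphenyl)-3,5,7-trihydroxychroman-6-yl]-4,5-dihydroxyphenyl}chromane-3,5,7-triol | Oc1cc(O)c2c(c1)O[C@H](c1cc(O)c(O)cc1-c1c(O)cc3c(c1O)C[C@H](O)[C@@H](c1ccc(O)c(O)c1)O3)[C@@H](O)C2 | target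

## Step count and risk

Total step count: 3. Longest linear sequence: 3 steps (1 → 4 → 6 → 7).

The three steps most likely to fail, in order of risk:

Step 2 (key coupling). The product catechol 6 is more easily oxidised than 4, so it can be drawn into further oxidation (cyclised A-type products, trimers). Ether-linked (C–O) dimers can also form, and the bromine may slow attack at C6. Low conversion, slow addition of the oxidant and pH 3 are meant to limit this, and a modest yield with recycling of 4 is expected. Fallback: set out from 1 instead of 4 and give up the blocking group. Oxidise 1 itself with laccase from Trametes versicolor under air in acetate buffer at pH 3.5, so that the (+)-catechin ring-B o-quinone F3 is trapped by ring A of unoxidised 1 at C8 (major) and at C6 (minor). The C6'–C6 dimer is then separated from the C6'–C8 isomer and the ether-linked dimers by preparative RP-18 HPLC. This fallback comes back to the route at 7 itself and bypasses 4, 6 and step 3; regiochemistry is then settled by separation rather than by blocking.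

Step 1 (C8-selective bromination through transient silyl ethers). Incomplete silylation, or loss of the 5-O-silyl group before bromination, would erode the selectivity and give 6-bromo and 6,8-dibromo material. Fallback: set out from 1 and use isolable ethers. Benzylate the four phenols (BnBr, K2CO3, DMF, 0 °C → rt) to 5,7,3',4'-tetra-O-benzyl-(+)-catechin F1. Brominate with NBS in CH2Cl2 (−78 °C → rt), which is regioselective for C8, to give 8-bromo-5,7,3',4'-tetra-O-benzyl-(+)-catechin F2. Remove the benzyl groups without touching C–Br using BCl3 and pentamethylbenzene in CH2Cl2 at −78 °C. This comes back to the route at 4.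

Step 3 (double hydrodebromination of a free decaphenol). The polyphenol may inhibit the catalyst, the second, hindered bromide may lag, and forcing the reaction risks hydrogenolysis of the benzylic C2–O bonds. Fallback: set out from 6 and change to a protected substrate and a radical mechanism. Acetylate all ten hydroxyls (Ac2O, pyridine, DMAP cat., rt) to the deca-O-acetyl-8,8''-dibromo derivative F4 of the target. Remove both bromines by radical chain reduction (Bu3SnH, AIBN, toluene, 90 °C) to give the deca-O-acetyl derivative F5 of the target. Deacetylate (K2CO3 cat., degassed MeOH, 0 °C, argon, then acidic resin). This comes back to the route at 7.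

## Further compounds

F1 | step 1 | 5,7,3',4'-tetra-O-benzyl-(+)-catechin (2R,3S) | c1ccc(cc1)COc1cc(OCc3ccccc3)c2c(c1)O[C@H](c1ccc(OCc3ccccc3)c(OCc3ccccc3)c1)[C@@H](O)C2
F2 | step 1 | 8-bromo-5,7,3',4'-tetra-O-benzyl-(+)-catechin (2R,3S) | c1ccc(cc1)COc1cc(OCc3ccccc3)c2c(c1Br)O[C@H](c1ccc(OCc3ccccc3)c(OCc3ccccc3)c1)[C@@H](O)C2
F3 | step 2 | (+)-catechin ring-B o-quinone, 4-[(2R,3S)-3,5,7-trihydroxychroman-2-yl]cyclohexa-3,5-diene-1,2-dione | Oc1cc(O)c2c(c1)O[C@H](C1=CC(=O)C(=O)C=C1)[C@@H](O)C2
F4 | step 3 | deca-O-acetyl-8,8''-dibromo derivative of the target | CC(=O)Oc1cc(OC(C)=O)c2c(c1Br)O[C@H](c1cc(OC(C)=O)c(OC(C)=O)cc1-c1c(OC(C)=O)c(Br)c3c(c1OC(C)=O)C[C@H](OC(C)=O)[C@@H](c1ccc(OC(C)=O)c(OC(C)=O)c1)O3)[C@@H](OC(C)=O)C2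
F5 | step 3 | deca-O-acetyl derivative of the target | CC(=O)Oc1cc(OC(C)=O)c2c(c1)O[C@H](c1cc(OC(C)=O)c(OC(C)=O)cc1-c1c(OC(C)=O)cc3c(c1OC(C)=O)C[C@H](OC(C)=O)[C@@H](c1ccc(OC(C)=O)c(OC(C)=O)c1)O3)[C@@H](OC(C)=O)C2
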